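**Strategy.** Carbons C7, C8 and C9 with their oxygens map onto D-tartaric acid once C1 of ring A, the arene carrying the glycerol ether, stands in for one carboxyl carbon. The route therefore rests on the C1–C7 bond: a nickel/photoredox decarboxylative arylation unites the mono-acid mono-ester of D-tartrate acetonide with a ring A bromide whose glycerol diol is masked as two TBDPS ethers. Because the C7 radical sits on a rigid dioxolane, the aryl group enters anti to the C8 ester, so fragment union and the threo C7/C8 relationship arise in one operation. Ring B is then attached at O8 by SNAr and every silicon group is removed together at the end.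

Key step: step 5

Remark (assumption): 4-fluoro-3,5-dimethoxybenzaldehyde and dimethyl 2,3-O-isopropylidene-D-tartrate are taken as purchasable; the target is (7R,8R), which the (S,S) tartrate delivers because the CIP priorities change, not the geometry.

Locants and abbreviation: C7 is the benzylic carbinol carbon, C8 the aryloxy carbon, C9 the hydroxymethyl carbon; ring A carries the glycerol ether, ring B the hydroxypropyl chain. ArA = 4-{[1,3-bis(tert-butyldiphenylsilyloxy)propan-2-yl]oxy}-3,5-dimethoxyphenyl.

**Step 1**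
Reactants: 1 4-bromo-2,6-dimethoxyphenol; 2 diethyl chloromalonate
Product: 3 diethyl 2-(4-bromo-2,6-dimethoxyphenoxy)malonate
Conditions: K2CO3, acetone, reflux
Reagents that add atoms: none
Why: Williamson-type SN2 O-alkylation in which the phenoxide of 1 displaces chloride from the doubly activated malonate carbon; the chloro malonate is chosen because, unlike the bromo analogue, it does not transfer electrophilic halogen to the electron-rich ring.

**Step 2**
Reactants: 3 diethyl 2-(4-bromo-2,6-dimethoxyphenoxy)malonate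
Product: 4 2-(4-bromo-2,6-dimethoxyphenoxy)propane-1,3-diol
Conditions: LiAlH4, THF, 0 °C; aqueous NaOH work-up
Reagents that add atoms: none
Why: Hydride reduction of both esters to the 1,3-diol, run at 0 °C so that the aryl bromide is not reduced.

**Step 3**
Reactants: 4 2-(4-bromo-2,6-dimethoxyphenoxy)propane-1,3-diol
Product: 5 ring A bromide ArA–Br, 5-bromo-2-{[1,3-bis(tert-butyldiphenylsilyloxy)propan-2-yl]oxy}-1,3-dimethoxybenzene
Conditions: TBDPSCl (2.3 equiv), imidazole, DMF, rt
Reagents that add atoms: tert-butyl(chloro)diphenylsilane, CC(C)(C)[Si](Cl)(c1ccccc1)c1ccccc1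
Why: Imidazole-promoted silylation of two primary alcohols; TBDPS ethers are chosen because they should survive hydride, aqueous acetic acid and alkoxide base and fall in the final fluoride step.

**Step 4**
Reactants: 6 dimethyl (4S,5S)-2,2-dimethyl-1,3-dioxolane-4,5-dicarboxylate (dimethyl 2,3-O-isopropylidene-D-tartrate)
Product: 7 (4S,5S)-5-(methoxycarbonyl)-2,2-dimethyl-1,3-dioxolane-4-carboxylic acid
Conditions: KOH (1.0 equiv), MeOH, 0 °C → rt; then aq HCl to pH 2, extraction
Reagents that add atoms: potassium hydroxide, [K+].[OH-]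
Why: Mono-saponification of a C2-symmetric diester, in which the first carboxylate deactivates the second ester toward hydroxide and either ester gives the same product; the trans stereocentres should not epimerise with one equivalent of base at low temperature.

**Step 5**
Reactants: 7 (4S,5S)-5-(methoxycarbonyl)-2,2-dimethyl-1,3-dioxolane-4-carboxylic acid (1.5 equiv); 5 ring A bromide ArA–Br
Product: 8 methyl (4S,5R)-5-ArA-2,2-dimethyl-1,3-dioxolane-4-carboxylate (trans)
Conditions: Ir[dF(CF3)ppy]2(dtbbpy)PF6 (2 mol%), NiCl2·glyme (10 mol%), 4,4'-di-tert-butyl-2,2'-bipyridine (15 mol%), Cs2CO3, degassed DMF, blue LEDs (450 nm), rt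
Reagents that add atoms: none
Why: The carboxylate of 7 is oxidised by the photoexcited trivalent iridium complex and loses CO2 to give a planar, nucleophilic α-oxy radical at C7, while zerovalent nickel inserts into the C–Br bond of 5; the aryl divalent nickel species captures the radical, reductive elimination from trivalent nickel forms C1–C7, and the reduced iridium complex returns nickel to the zerovalent state. The closest known reaction type is the nickel/photoredox dual-catalytic decarboxylative arylation of α-oxy carboxylic acids with aryl bromides, which is established for cyclic ketal-protected α-oxy acids. No ring is closed. The new stereocentre C7 is set by substrate control: the radical has lost the configuration of the acid, and the aryl nickel unit approaches the dioxolane face anti to the CO2Me group at C8, giving the trans (4S,5R) ring, which is the (7R) threo array next to the untouched tartrate carbon that becomes (8R). The step needs trans diastereoselection and cross-coupling in preference to hydrogen-atom quenching of the radical; the first is secured by the 1,2-relationship on the five-membered ring, the second by the excess of 7 and by the meta-methoxy groups and twisted para-alkoxy group, which keep the bromide reactive toward oxidative addition.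

**Step 6**
Reactants: 8 methyl (4S,5R)-5-ArA-2,2-dimethyl-1,3-dioxolane-4-carboxylate
Product: 9 [(4R,5R)-5-ArA-2,2-dimethyl-1,3-dioxolan-4-yl]methanol
Conditions: LiBH4, THF/MeOH, 0 °C → rt
Reagents that add atoms: none
Why: Chemoselective borohydride reduction of the α-alkoxy ester to the C9 primary alcohol; no enolate is formed, so C8 keeps its configuration (the descriptor changes only through CIP priority), and the silyl ethers and ketal are inert.

**Step 7**
Reactants: 9 [(4R,5R)-5-ArA-2,2-dimethyl-1,3-dioxolan-4-yl]methanol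
Product: 10 (1R,2R)-1-ArA-propane-1,2,3-triol
Conditions: AcOH/THF/H2O (3:1:1), 50 °C
Reagents that add atoms: none
Why: Acid-catalysed hydrolysis of the isopropylidene ketal under weakly acidic conditions that should leave primary TBDPS ethers intact and not ionise the benzylic C7–O bond, so both stereocentres are retained.

**Step 8**
Reactants: 10 (1R,2R)-1-ArA-propane-1,2,3-triol
Product: 11 (4R,5R)-4-ArA-2,2-di-tert-butyl-1,3,2-dioxasilinan-5-ol (O7/O9 silylene, O8–H free)
Conditions: tBu2Si(OTf)2 (1.05 equiv), 2,6-lutidine, CH2Cl2, −20 → 0 °C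
Reagents that add atoms: di-tert-butylsilyl bis(trifluoromethanesulfonate), CC(C)(C)[Si](OS(=O)(=O)C(F)(F)F)(OS(=O)(=O)C(F)(F)F)C(C)(C)C
Why: Cyclic silylene formation, in which the reagent silylates the primary O9 first and then closes the unstrained six-membered ring onto O7 in preference to the strained five-membered ring through O8, leaving O8–H as the only free hydroxyl.

**Step 9**
Reactants: 11 (4R,5R)-4-ArA-2,2-di-tert-butyl-1,3,2-dioxasilinan-5-ol; 12 4-fluoro-3,5-dimethoxybenzaldehyde
Product: 14 ring B aldehyde (4-{[(4R,5R)-4-ArA-2,2-di-tert-butyl-1,3,2-dioxasilinan-5-yl]oxy}-3,5-dimethoxybenzaldehyde), via potassium alkoxide 13 (not isolated)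
Conditions: KN(SiMe3)2 (1.0 equiv), THF, −78 → 0 °C; then 12 (1.5 equiv), DMF, 0 °C → rt
Reagents that add atoms: none
Why: Nucleophilic aromatic substitution (SNAr, addition–elimination), in which the O8 alkoxide adds to the fluorine-bearing carbon activated by the para formyl group and fluoride is expelled; the C8–O bond is never broken, so C8 retains its configuration, and migration of the silylene to O8 would require a strained five-membered ring.

**Step 10**
Reactants: 14 ring B aldehyde
Product: 15 ethyl (E)-3-(4-{[(4R,5R)-4-ArA-2,2-di-tert-butyl-1,3,2-dioxasilinan-5-yl]oxy}-3,5-dimethoxyphenyl)acrylate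
Conditions: Ph3P=CHCO2Et, toluene, 80 °C
Reagents that add atoms: ethyl (triphenylphosphoranylidene)acetate, CCOC(=O)C=P(c1ccccc1)(c1ccccc1)c1ccccc1
Why: Wittig olefination with a stabilised ylide, which should give the (E)-cinnamate under neutral conditions that tolerate the silyl groups and the aryl ether.

**Step 11**
Reactants: 15 ethyl (E)-cinnamate
Product: 16 ethyl 3-(4-{[(4R,5R)-4-ArA-2,2-di-tert-butyl-1,3,2-dioxasilinan-5-yl]oxy}-3,5-dimethoxyphenyl)propanoate
Conditions: H2 (1 atm), 10% Pd/C, EtOAc, rt
Reagents that add atoms: none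
Why: Heterogeneous catalytic hydrogenation of the conjugated alkene in a neutral solvent, under which the silylated benzylic C7–O bond and the aryl ethers should not be hydrogenolysed.

**Step 12**
Reactants: 16 ethyl propanoate
Product: 17 3-(4-{[(4R,5R)-4-ArA-2,2-di-tert-butyl-1,3,2-dioxasilinan-5-yl]oxy}-3,5-dimethoxyphenyl)propan-1-ol
Conditions: LiBH4, THF/MeOH, 0 °C → rt
Reagents that add atoms: none
Why: Borohydride reduction of the ethyl ester to the 3-hydroxypropyl chain without touching the silicon protecting groups.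

**Step 13**
Reactants: 17 protected alcohol
Product: 18 (1R,2R)-1-[4-(1,3-dihydroxypropan-2-yloxy)-3,5-dimethoxyphenyl]-2-[4-(3-hydroxypropyl)-2,6-dimethoxyphenoxy]propane-1,3-diol (target)
Conditions: HF·pyridine, pyridine, THF, 0 °C → rt
Reagents that add atoms: none
Why: Fluoride-mediated global desilylation, in which buffered HF·pyridine cleaves the silylene and both TBDPS ethers through Si–F bond formation without acidity sufficient to ionise the benzylic C7 position, so the (7R,8R) pentaol should be released unchanged.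

**Compound list**
1 | 4-bromo-2,6-dimethoxyphenol | COc1cc(Br)cc(OC)c1O | starting material
2 | diethyl chloromalonate | CCOC(=O)C(Cl)C(=O)OCC | starting material
3 | diethyl 2-(4-bromo-2,6-dimethoxyphenoxy)malonate | CCOC(=O)C(Oc1c(OC)cc(Br)cc1OC)C(=O)OCC | intermediate
4 | 2-(4-bromo-2,6-dimethoxyphenoxy)propane-1,3-diol | COc1cc(Br)cc(OC)c1OC(CO)CO | intermediate
5 | 5-bromo-2-{[1,3-bis(tert-butyldiphenylsilyloxy)propan-2-yl]oxy}-1,3-dimethoxybenzene (ArA–Br) | COc1cc(Br)cc(OC)c1OC(CO[Si](c1ccccc1)(c1ccccc1)C(C)(C)C)CO[Si](c1ccccc1)(c1ccccc1)C(C)(C)C | intermediate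
6 | dimethyl (4S,5S)-2,2-dimethyl-1,3-dioxolane-4,5-dicarboxylate | COC(=O)[C@H]1OC(C)(C)O[C@@H]1C(=O)OC | starting material
7 | (4S,5S)-5-(methoxycarbonyl)-2,2-dimethyl-1,3-dioxolane-4-carboxylic acid | OC(=O)[C@H]1OC(C)(C)O[C@@H]1C(=O)OC | intermediate
8 | methyl (4S,5R)-5-ArA-2,2-dimethyl-1,3-dioxolane-4-carboxylate (trans) | COc1cc([C@H]2OC(C)(C)O[C@@H]2C(=O)OC)cc(OC)c1OC(CO[Si](c1ccccc1)(c1ccccc1)C(C)(C)C)CO[Si](c1ccccc1)(c1ccccc1)C(C)(C)C | intermediate
9 | [(4R,5R)-5-ArA-2,2-dimethyl-1,3-dioxolan-4-yl]methanol | COc1cc([C@H]2OC(C)(C)O[C@@H]2CO)cc(OC)c1OC(CO[Si](c1ccccc1)(c1ccccc1)C(C)(C)C)CO[Si](c1ccccc1)(c1ccccc1)C(C)(C)C | intermediate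
10 | (1R,2R)-1-ArA-propane-1,2,3-triol | COc1cc([C@@H](O)[C@H](O)CO)cc(OC)c1OC(CO[Si](c1ccccc1)(c1ccccc1)C(C)(C)C)CO[Si](c1ccccc1)(c1ccccc1)C(C)(C)C | intermediate
11 | (4R,5R)-4-ArA-2,2-di-tert-butyl-1,3,2-dioxasilinan-5-ol | COc1cc([C@H]2O[Si](C(C)(C)C)(C(C)(C)C)OC[C@H]2O)cc(OC)c1OC(CO[Si](c1ccccc1)(c1ccccc1)C(C)(C)C)CO[Si](c1ccccc1)(c1ccccc1)C(C)(C)C | intermediate
12 | 4-fluoro-3,5-dimethoxybenzaldehyde | COc1cc(C=O)cc(OC)c1F | starting material
13 | potassium (4R,5R)-4-ArA-2,2-di-tert-butyl-1,3,2-dioxasilinan-5-olate | COc1cc([C@H]2O[Si](C(C)(C)C)(C(C)(C)C)OC[C@H]2[O-])cc(OC)c1OC(CO[Si](c1ccccc1)(c1ccccc1)C(C)(C)C)CO[Si](c1ccccc1)(c1ccccc1)C(C)(C)C.[K+] | intermediate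
14 | 4-{[(4R,5R)-4-ArA-2,2-di-tert-butyl-1,3,2-dioxasilinan-5-yl]oxy}-3,5-dimethoxybenzaldehyde | COc1cc([C@H]2O[Si](C(C)(C)C)(C(C)(C)C)OC[C@H]2Oc2c(OC)cc(C=O)cc2OC)cc(OC)c1OC(CO[Si](c1ccccc1)(c1ccccc1)C(C)(C)C)CO[Si](c1ccccc1)(c1ccccc1)C(C)(C)C | intermediate
15 | ethyl (E)-3-(4-{[(4R,5R)-4-ArA-2,2-di-tert-butyl-1,3,2-dioxasilinan-5-yl]oxy}-3,5-dimethoxyphenyl)acrylate | COc1cc([C@H]2O[Si](C(C)(C)C)(C(C)(C)C)OC[C@H]2Oc2c(OC)cc(/C=C/C(=O)OCC)cc2OC)cc(OC)c1OC(CO[Si](c1ccccc1)(c1ccccc1)C(C)(C)C)CO[Si](c1ccccc1)(c1ccccc1)C(C)(C)C | intermediate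
16 | ethyl 3-(4-{[(4R,5R)-4-ArA-2,2-di-tert-butyl-1,3,2-dioxasilinan-5-yl]oxy}-3,5-dimethoxyphenyl)propanoate | COc1cc([C@H]2O[Si](C(C)(C)C)(C(C)(C)C)OC[C@H]2Oc2c(OC)cc(CCC(=O)OCC)cc2OC)cc(OC)c1OC(CO[Si](c1ccccc1)(c1ccccc1)C(C)(C)C)CO[Si](c1ccccc1)(c1ccccc1)C(C)(C)C | intermediate
17 | 3-(4-{[(4R,5R)-4-ArA-2,2-di-tert-butyl-1,3,2-dioxasilinan-5-yl]oxy}-3,5-dimethoxyphenyl)propan-1-ol | COc1cc([C@H]2O[Si](C(C)(C)C)(C(C)(C)C)OC[C@H]2Oc2c(OC)cc(CCCO)cc2OC)cc(OC)c1OC(CO[Si](c1ccccc1)(c1ccccc1)C(C)(C)C)CO[Si](c1ccccc1)(c1ccccc1)C(C)(C)C | intermediate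
18 | (1R,2R)-1-[4-(1,3-dihydroxypropan-2-yloxy)-3,5-dimethoxyphenyl]-2-[4-(3-hydroxypropyl)-2,6-dimethoxyphenoxy]propane-1,3-diol | COc1cc([C@@H](O)[C@@H](CO)Oc2c(OC)cc(CCCO)cc2OC)cc(OC)c1OC(CO)CO | target

**Step count.** Total: 13 steps. Longest linear sequence: 12 steps (steps 1–3, then 5–13).

**Steps most likely to fail**

Step 5. Oxidative addition of nickel to the electron-rich bromide may lag behind radical generation, so that the C7 radical is lost to hydrogen-atom abstraction or the carboxylate is O-arylated instead. The fallback sets out from 7, which is condensed with N-hydroxyphthalimide and N,N'-diisopropylcarbodiimide (DMAP cat., CH2Cl2) to give the redox-active ester 4-(1,3-dioxoisoindolin-2-yl) 5-methyl (4S,5S)-2,2-dimethyl-1,3-dioxolane-4,5-dicarboxylate F1. This is joined to 5 by nickel-catalysed reductive cross-electrophile coupling (NiBr2·glyme, 4,4'-di-tert-butyl-2,2'-bipyridine, Zn dust, DMA, rt). The same C7 radical is then released by single-electron reduction without a photocatalyst, should again be captured anti to the C8 ester, and the route comes back at 8.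

Step 9. Addition of the hindered secondary alkoxide to a fluorine-bearing carbon flanked by two methoxy groups may be slower than reversible hemiacetal formation at the aldehyde or base-induced consumption of the aldehyde. The fallback sets out from 11 and uses palladium-catalysed C–O cross-coupling with purchased 4-bromo-3,5-dimethoxybenzaldehyde ([Pd(allyl)Cl]2, the bulky biaryl di-tert-butylphosphine RockPhos, Cs2CO3, toluene, 90 °C). Reductive elimination from an aryl palladium alkoxide replaces addition–elimination, no free alkoxide is needed, no new compound is made on the way (F0), and the route comes back at 14.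

Step 2. The half-reduced malonate may enolise and expel the newly formed alkoxide by E1cB elimination, leading to 2-aryloxyallyl by-products, or excess hydride may remove the aryl bromine. The fallback sets out from 1 and forms the aryl ether directly by Mitsunobu reaction (PPh3, DIAD, toluene, 0 → 60 °C) with 1,3-bis(tert-butyldiphenylsilyloxy)propan-2-ol F2, itself obtained from glycerol by silylation of the two primary hydroxyls (TBDPSCl 2 equiv, imidazole, CH2Cl2, 0 °C). No malonate is involved and the route comes back at 5.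

**Further compounds**
F1 | step 5 | 4-(1,3-dioxoisoindolin-2-yl) 5-methyl (4S,5S)-2,2-dimethyl-1,3-dioxolane-4,5-dicarboxylate | O=C(ON2C(=O)c3ccccc3C2=O)[C@H]1OC(C)(C)O[C@@H]1C(=O)OC
F0 | step 9 | none | none
F2 | step 2 | 1,3-bis(tert-butyldiphenylsilyloxy)propan-2-ol | OC(CO[Si](c1ccccc1)(c1ccccc1)C(C)(C)C)CO[Si](c1ccccc1)(c1ccccc1)C(C)(C)C
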